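**Starved end.** Sunday's run, with nucleophile charged at 0.690 of the electrophile, gains 6.9 percentage points of target from 1.00 min to 2.00 min but 1.2 points from 4.00 min to 5.00 min. I read this slowing in Sunday's run as the acid set free binding a nucleophile, so that each substitution would cost two nucleophile.

common to all: electrophile 0.10 M

| run | nucleophile | remark | time |
|---|---|---|---|
| Sunday's | 0.069 M | run made earlier |  |
| Saturday's | 1.1 M | run made earlier |  |
| beta | 0.0500 M |  | 10 min |
| epsilon | 0.100 M |  | 10 min |
| gamma | 0.200 M |  | 10 min |
| theta | 0.400 M |  | 10 min |
| alpha | 0.800 M |  | 10 min |

- Sunday's (time / min: target / %): 1.00: 11.2; 2.00: 18.1; 3.00: 22.3; 4.00: 25.6; 5.00: 26.8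
- Saturday's (time / min: target / %): 0.417: 51.2; 1.33: 47.3; 2.50: 24.9; 4.00: 10.3; 5.00: 5.2

(standard deviation of a reading: 0.5 percentage points)

- steps thought possible: electrophile + nucleophile -> acid set free + target; nucleophile + acid set free <-> protonated nucleophile; nucleophile + target -> over-reaction product
- "hardly changes" means that all values lie within two and a half points (for a concentration: within two and a half percent of the largest)

- amount of target at the end, in percent of the electrophile charged for beta, epsilon, gamma, theta, alpha, in this order
- how that number moves from the first to the last of them (falls, then rises / hardly changes / falls all the way / rises, then falls / rises all the way)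

I call the ration the share of the electrophile charge that the nucleophile charge can turn at two nucleophile per substitution, which for beta is 25.0%. For a starved flask I take the ration as the large term and treat over-reaction as a small correction to it.

**Flooded end.** Saturday's run, with nucleophile at 11.0 of the electrophile, is close to pseudo-first-order. Its target stands at 51.2% at 0.417 min and falls to 5.2% at 5.00 min. Its readings from 2.50 min to 5.00 min read as a time constant of 1.60 min for the fall of the target, shorter than the 10 min the new flasks get.

**Between them.** I expect beta just under its ration, and the row to climb at first as the ration climbs. Alpha, with nucleophile at 8.00 of the electrophile, should resemble Saturday's run, so I expect the row to turn back somewhere between.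

**The forecast.** It gives 22.7%, 40.7%, 57%, 33% and 2.6%, so the row rises, then falls; its own words are “Low nucleophile starves the reaction, while high nucleophile over-reacts the target”.

**The flasks.** They give 23.6%, 41.0%, 56.5%, 30.8% and 1.97%, and the row rises, then falls.

    electrophile + nucleophile → acid set free + target (k = 2.28 M⁻¹ min⁻¹)
    nucleophile + acid set free ⇌ protonated nucleophile, settled at all times (K = 3100 M⁻¹)
    nucleophile + target → over-reaction product (k = 0.807 M⁻¹ min⁻¹)

**Beta's balance.** In beta at 10.0 min, substitution uses nucleophile 9.0 times as fast as over-reaction, and the target's half-life against over-reaction, 6.5 h, is longer than the 10 min of the run. Beta has then turned 24.8% of its electrophile against a ration of 25.0%, with 4.4% of its nucleophile left. Epsilon has a ration of 50.0% and at 10.0 min has turned 46.1% of its electrophile.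

(The data were generated by integration from invented constants.)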